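- A charge of 0.627 M of reagent goes into 0.57 M of substrate over some seconds, and you want to know whether stretching those seconds costs target. Here are the flasks, the readings and the question.

| setting | gamma | beta | epsilon | cedar | maple | alder |
|---|---|---|---|---|---|---|
| substrate | 0.38 M | 0.85 M | 0.57 M | 0.57 M | 0.57 M | 0.57 M |
| reagent | 0.627 M (fed, over 4.0 s) | 0.627 M (fed, over 4.0 s) | 1.3 M (fed, over 4.0 s) | 0.627 M (fed, over 4.0 s) | 0.627 M (fed, over 8.0 s) | 0.627 M (fed, over 15 s) |
| remark | run made earlier; the fed solution adds 0.50 times the starting volume | run made earlier; the fed solution adds 0.50 times the starting volume | run made earlier; the fed solution adds 0.50 times the starting volume | the fed solution adds 0.50 times the starting volume | the fed solution adds 0.50 times the starting volume | the fed solution adds 0.50 times the starting volume |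
| time |  |  |  | 15 min | 15 min | 15 min |

| run | time / min | target / % |
|---|---|---|
| gamma | 2.50 | 16.1 |
| gamma | 5.00 | 14.9 |
| gamma | 8.00 | 15.7 |
| gamma | 10.0 | 16.3 |
| gamma | 12.0 | 15.7 |
| beta | 2.50 | 14.0 |
| beta | 5.00 | 14.5 |
| beta | 8.00 | 13.9 |
| beta | 10.0 | 14.3 |
| beta | 12.0 | 14.7 |
| epsilon | 1.00 | 26.9 |
| epsilon | 2.00 | 27.4 |
| epsilon | 3.00 | 26.3 |
| epsilon | 6.00 | 26.6 |
| epsilon | 12.0 | 26.9 |

(scatter of a reading: 0.5 percentage points)

- amounts are per litre of the starting volume; all of the dose is in the solution fed
- "hardly changes" means that all values lie within two and a half points (for a concentration: within two and a half percent of the largest)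

1. [target] at the end for cedar, maple, alder, in this order
2. the shape of the row from first to last (falls all the way / hardly changes / rises all the way / rises, then falls / falls, then rises)

- Follow one substrate molecule. I take it that at each instant it can meet reagent and become target, or leave by a route that needs no reagent. At steady [reagent] the capture is pseudo-first-order, so the odds of target should grow in step with [reagent].
- The readings allow a test. Gamma and beta average 15.0% at a full [reagent] of 0.418 M, and epsilon averages 26.8% at 0.867 M.
- The capture ratio, a selectivity factor, is the odds of target per molar of reagent met, and gamma with beta give 0.423 M⁻¹. Epsilon, a separate run, reads 0.423 M⁻¹, so the two readings of the ratio agree across the change of dose.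
- First instants: [reagent] climbs from zero, so a molecule leaving early meets little of it. I estimate the rate at which substrate is lost from epsilon, whose first reading, at 1.00 min, already stands at the plateau within the scatter. On a single exponential that reading puts the rate at no less than 0.0664 s⁻¹, and I take this floor as my estimate, a lifetime of about 15.1 s, which is longer than cedar's feed and about equal to alder's.
- Middle: a ramp weighted by that exit gives a mean [reagent] met of the full value times (1 − exp(−x))/x, with x the rate times the feed time. Scaled so that cedar, fed like the earlier runs, keeps the full value, this leaves 0.369 M for maple and 0.301 M for alder.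
- End: the target readings of the earlier runs stay level within the scatter, and the target sits in 1.50 starting volumes. My row is therefore 0.0570 M, 0.0513 M, 0.0429 M.
- The forecast differs from my row: it gives 0.086 M, 0.087 M, 0.088 M, a row that hardly changes, on the ground that “feed time should barely matter”.

- The flask gives 0.0578 M, 0.0518 M and 0.0437 M for cedar, maple and alder, a row that falls all the way, with alder lower than cedar.

    reagent + intermediate B → side product B (k = 0.0370 M⁻¹ s⁻¹)
    2 substrate → homo dimer (k = 0.0170 M⁻¹ s⁻¹)
    substrate → side product A (k = 0.0460 s⁻¹)
    intermediate A → intermediate B (k = 0.0270 s⁻¹)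
    substrate + reagent → target (k = 0.0380 M⁻¹ s⁻¹)
    substrate ⇌ intermediate A (K = 0.120, k = 0.0100 s⁻¹)
    substrate → intermediate B (k = 0.0150 s⁻¹)

- At the end of alder's feed, 0.250 min, substrate is down to 28.7% with target at 5.95%. Put alder's final yield of 11.5% through 0.423 M⁻¹, and the mean [reagent] its substrate met comes to 0.307 M, against a full 0.418 M.

(The runs are simulated from invented constants.)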